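**Plan**

- Flavanone numbering is used throughout (O1, C2, C3, C4=O; ring A carries O5, C7-OMe, C8-prenyl; ring B is the 7-hydroxy-2,2-dimethylchromen-6-yl group on C2).
- Retrosynthesis: the C2–C3 bond of ring C is cut first, which leaves a diazomethyl ketone on ring A and an O1–CH2 benzyl ether to ring B. This works because C2 is benzylic to the dioxygenated ring B and bonded to O1, so in the open ether its two hydrogens are doubly activated and stand 1,6 to a carbene carbon at C3.
- Further cuts: the O1–CH2 ether bond (Mitsunobu), the C8–prenyl bond (traced to an O5 prenyl ether, Claisen–Cope), the diazo carbon (acetyl group), and in ring B the CH2 carbon (formylation) and the dimethylpyran ring (resorcinol plus 3-methylbut-2-enoic acid).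
- Forward: the pyran ring of ring B is built first, rings A and B are joined through O1–CH2, the prenyl group is moved from O5 to C8, the acetyl group becomes the diazoketone, and ring C is closed last.
- Stereochemistry: C2 is the only stereocentre. It is set in the ring-closing insertion by a chiral dirhodium tetracarboxylate that selects one of the two enantiotopic benzylic hydrogens; the single remaining step is run under buffered, non-basic conditions.

Key step: step 13

Assumption: the sense of induction of Rh2(PTTL)4 in this 1,6-insertion must be established on the first run; the complex is then used as the enantiomer that delivers (2S).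

**Route**

Step 1
Reactants: 1 2,4,6-trihydroxyacetophenone
Product: 2 2,6-dihydroxy-4-methoxyacetophenone
Conditions: Me2SO4 (1.0 equiv), K2CO3, acetone, reflux
Reagents that add atoms: dimethyl sulfate, COS(=O)(=O)OC
Why: Williamson O-methylation; the 4-OH is the only hydroxyl not chelated to the acetyl carbonyl and is the most acidic, so one equivalent of the sulfate should methylate it selectively.

Step 2
Reactants: 2 2,6-dihydroxy-4-methoxyacetophenone; 3 prenyl bromide
Product: 4 1-[2-hydroxy-4-methoxy-6-(3-methylbut-2-enyloxy)phenyl]ethanone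
Conditions: K2CO3, acetone, reflux
Reagents that add atoms: none
Why: Williamson etherification of a symmetrical bis-phenol; once one oxygen is alkylated the other is locked in a hydrogen bond to the ketone and reacts much more slowly, so the mono-ether should result.

Step 3
Reactants: 5 resorcinol; 6 3-methylbut-2-enoic acid
Product: 7 7-hydroxy-2,2-dimethylchroman-4-one
Conditions: P2O5 in MeSO3H (1:10 w/w), 70 °C
Reagents that add atoms: none
Why: Friedel–Crafts acylation para to one hydroxyl followed by intramolecular oxa-Michael addition of the other (chromanone annulation), a standard entry to 2,2-dimethylchromanones.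

Step 4
Reactants: 7 7-hydroxy-2,2-dimethylchroman-4-one
Product: 9 7-hydroxy-2,2-dimethyl-2H-chromene, via chroman-4-ol 8 (not isolated)
Conditions: NaBH4, MeOH/THF, 0 °C to rt; then 4 M aq. HCl, THF, rt, short contact
Reagents that add atoms: none
Why: borohydride reduction of the ketone followed by acid-catalysed E1 dehydration, which is easy because the C4 cation is stabilised by the ring oxygen and the para hydroxyl; short acid contact limits oligomerisation of the electron-rich chromene.

Step 5
Reactants: 9 7-hydroxy-2,2-dimethyl-2H-chromene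
Product: 10 7-hydroxy-2,2-dimethyl-2H-chromene-6-carbaldehyde
Conditions: MgCl2 (anhydrous), Et3N, (CH2O)n, MeCN, reflux
Reagents that add atoms: paraformaldehyde (as formaldehyde), C=O
Why: magnesium phenoxide-directed ortho-formylation (Casnati–Skattebøl), which should go to the open C6 position (para to the ring oxygen) and not to C8 between the two oxygens.

Step 6
Reactants: 10 7-hydroxy-2,2-dimethyl-2H-chromene-6-carbaldehyde
Product: 11 2,2-dimethyl-7-[(triisopropylsilyl)oxy]-2H-chromene-6-carbaldehyde
Conditions: TIPSCl, imidazole, DMF, rt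
Reagents that add atoms: triisopropylsilyl chloride, CC(C)[Si](Cl)(C(C)C)C(C)C
Why: standard silylation of a phenol; TIPS is chosen over a smaller silyl group because it resists O-to-O migration and base in the later steps.

Step 7
Reactants: 11 2,2-dimethyl-7-[(triisopropylsilyl)oxy]-2H-chromene-6-carbaldehyde
Product: 12 {2,2-dimethyl-7-[(triisopropylsilyl)oxy]-2H-chromen-6-yl}methanol
Conditions: NaBH4, THF/MeOH (4:1), −10 to 0 °C; sat. aq. NH4Cl
Reagents that add atoms: none
Why: borohydride reduction of an aryl aldehyde; low temperature and the bulky TIPS group should prevent silyl transfer from the phenolic to the benzylic oxygen.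

Step 8
Reactants: 4 1-[2-hydroxy-4-methoxy-6-(3-methylbut-2-enyloxy)phenyl]ethanone; 12 {2,2-dimethyl-7-[(triisopropylsilyl)oxy]-2H-chromen-6-yl}methanol
Product: 13 1-[4-methoxy-2-(3-methylbut-2-enyloxy)-6-({2,2-dimethyl-7-[(triisopropylsilyl)oxy]-2H-chromen-6-yl}methoxy)phenyl]ethanone
Conditions: PPh3, DIAD, THF, 0 °C to rt (4 in slight excess)
Reagents that add atoms: none
Why: Mitsunobu etherification of a chelated ortho-acyl phenol with a primary benzylic alcohol, which forms the O1–CH2 bond under neutral conditions that spare the silyl ether and the chromene.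

Step 9
Reactants: 13 1-[4-methoxy-2-(3-methylbut-2-enyloxy)-6-({2,2-dimethyl-7-[(triisopropylsilyl)oxy]-2H-chromen-6-yl}methoxy)phenyl]ethanone
Product: 15 1-[6-hydroxy-4-methoxy-3-(3-methylbut-2-enyl)-2-({2,2-dimethyl-7-[(triisopropylsilyl)oxy]-2H-chromen-6-yl}methoxy)phenyl]ethanone, via ortho-dienone 14 (not isolated)
Conditions: Eu(fod)3 (10 mol%; fod = 6,6,7,7,8,8,8-heptafluoro-2,2-dimethyl-3,5-octanedionate), CHCl3 (acid-free), 60–70 °C, sealed tube
Reagents that add atoms: none
Why: Lewis-acid-accelerated aromatic Claisen shift of the O5 prenyl ether to C6 (reverse-prenyl dienone 14), followed by a Cope shift to C8 (para to O5, now a normal prenyl group) because the crowded dienone enolises slowly, and then tautomerisation to the chelated phenol; the benzyl ether cannot take part in a sigmatropic shift.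

Step 10
Reactants: 15 1-[6-hydroxy-4-methoxy-3-(3-methylbut-2-enyl)-2-({2,2-dimethyl-7-[(triisopropylsilyl)oxy]-2H-chromen-6-yl}methoxy)phenyl]ethanone
Product: 16 1-[4-methoxy-3-(3-methylbut-2-enyl)-6-[(triisopropylsilyl)oxy]-2-({2,2-dimethyl-7-[(triisopropylsilyl)oxy]-2H-chromen-6-yl}methoxy)phenyl]ethanone
Conditions: TIPSCl, imidazole, DMAP (cat.), DMF, 40 °C
Reagents that add atoms: triisopropylsilyl chloride, CC(C)[Si](Cl)(C(C)C)C(C)C
Why: silylation of the chelated phenol, whose second ortho position is unsubstituted; the silyl group leaves O5 without any C–H within reach of the later carbenoid and blocks O–H insertion.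

Step 11
Reactants: 16 1-[4-methoxy-3-(3-methylbut-2-enyl)-6-[(triisopropylsilyl)oxy]-2-({2,2-dimethyl-7-[(triisopropylsilyl)oxy]-2H-chromen-6-yl}methoxy)phenyl]ethanone
Product: 17 4,4,4-trifluoro-1-[4-methoxy-3-(3-methylbut-2-enyl)-6-[(triisopropylsilyl)oxy]-2-({2,2-dimethyl-7-[(triisopropylsilyl)oxy]-2H-chromen-6-yl}methoxy)phenyl]butane-1,3-dione (largely enolised; used crude)
Conditions: LiN(SiMe3)2 (1.1 equiv), THF, −78 °C; CF3CO2CH2CF3, −78 °C, 10 min; cold 5% aq. HCl wash
Reagents that add atoms: 2,2,2-trifluoroethyl trifluoroacetate, O=C(OCC(F)(F)F)C(F)(F)F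
Why: Claisen-type C-acylation of the kinetic lithium enolate of the methyl ketone (the only acidic C–H), kept short and cold so that the neighbouring aryl silyl ether stays in place.

Step 12
Reactants: 17 the trifluoroacetyl diketone from step 11
Product: 18 2-diazo-1-[4-methoxy-3-(3-methylbut-2-enyl)-6-[(triisopropylsilyl)oxy]-2-({2,2-dimethyl-7-[(triisopropylsilyl)oxy]-2H-chromen-6-yl}methoxy)phenyl]ethanone
Conditions: MsN3 (1.5 equiv), Et3N (1.5 equiv), H2O (1 equiv), MeCN, rt
Reagents that add atoms: methanesulfonyl azide, CS(=O)(=O)N=[N+]=[N-]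
Why: detrifluoroacetylative diazo transfer (Regitz-type): the activated diketone takes the N2 unit from the sulfonyl azide and the trifluoroacetyl group leaves on the sulfonamide nitrogen, giving the diazomethyl ketone under mild amine-base conditions.

Step 13
Reactants: 18 the diazomethyl ketone from step 12
Product: 19 (2S)-7-methoxy-8-(3-methylbut-2-enyl)-5-[(triisopropylsilyl)oxy]-2-{2,2-dimethyl-7-[(triisopropylsilyl)oxy]-2H-chromen-6-yl}chroman-4-one
Conditions: Rh2(PTTL)4 (2 mol%; PTTL = N-phthaloyl-tert-leucinate; ligand enantiomer chosen for the (2S) product), CH2Cl2, slow addition of 18 to about 0.01 M, −20 °C to rt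
Reagents that add atoms: none
Why: Loss of N2 at the divalent rhodium centre gives an electrophilic carbenoid at C3, which inserts in a concerted, hydride-transfer-like three-centre transition state into one C–H bond of the O1–CH2 group and so forms the C2–C3 bond. The closest known reaction type is the formation of 2-substituted chroman-4-ones from ortho-alkoxyaryl diazoketones with homochiral dirhodium tetracarboxylates. Ring C closes by 1,6-insertion through a six-membered transition-state ring, because the 1,5-position is O1 and carries no hydrogen. C2 is the only new stereocentre and is set by the catalyst alone, whose chiral carboxylate ligands distinguish the two enantiotopic benzylic hydrogens (sense as in the assumption). The step needs C–H insertion to win over oxonium ylide formation at O1 with 1,2-benzyl shift, over cyclopropanation of the two alkenes and over attack at O5. It is helped by the double activation of the C–H bond (alpha to O1, benzylic to electron-rich ring B), by the known preference of rhodium carboxylates for insertion over ylide formation, by the fact that both alkenes could reach the carbenoid only through strained meta-bridged or medium rings, by the bulky silyl group on O5 with no C–H in reach, and by high dilution against intermolecular reactions.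

Step 14
Reactants: 19 the bis-silyl flavanone from step 13
Product: 20 maackiaflavanone A, (2S)-5-hydroxy-2-(7-hydroxy-2,2-dimethyl-2H-chromen-6-yl)-7-methoxy-8-(3-methylbut-2-enyl)chroman-4-one
Conditions: HF·pyridine, excess pyridine, THF, 0 °C to rt
Reagents that add atoms: none
Why: fluoride cleavage of both aryl silyl ethers under buffered, non-basic conditions, which should avoid base-induced opening of ring C to the chalcone (and so loss of C2 configuration) and leave the prenyl and chromene alkenes untouched.

**Compound list**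

1 | 2,4,6-trihydroxyacetophenone | CC(=O)c1c(O)cc(O)cc1O | starting material
2 | 2,6-dihydroxy-4-methoxyacetophenone | COc1cc(O)c(C(C)=O)c(O)c1 | intermediate
3 | prenyl bromide (1-bromo-3-methylbut-2-ene) | CC(C)=CCBr | starting material
4 | 1-[2-hydroxy-4-methoxy-6-(3-methylbut-2-enyloxy)phenyl]ethanone | COc1cc(O)c(C(C)=O)c(OCC=C(C)C)c1 | intermediate
5 | resorcinol | Oc1cccc(O)c1 | starting material
6 | 3-methylbut-2-enoic acid | CC(C)=CC(=O)O | starting material
7 | 7-hydroxy-2,2-dimethylchroman-4-one | CC1(C)CC(=O)c2ccc(O)cc2O1 | intermediate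
8 | 7-hydroxy-2,2-dimethylchroman-4-ol (racemic, not isolated) | CC1(C)CC(O)c2ccc(O)cc2O1 | intermediate
9 | 7-hydroxy-2,2-dimethyl-2H-chromene | CC1(C)C=Cc2ccc(O)cc2O1 | intermediate
10 | 7-hydroxy-2,2-dimethyl-2H-chromene-6-carbaldehyde | CC1(C)C=Cc2cc(C=O)c(O)cc2O1 | intermediate
11 | 2,2-dimethyl-7-[(triisopropylsilyl)oxy]-2H-chromene-6-carbaldehyde | CC1(C)C=Cc2cc(C=O)c(O[Si](C(C)C)(C(C)C)C(C)C)cc2O1 | intermediate
12 | {2,2-dimethyl-7-[(triisopropylsilyl)oxy]-2H-chromen-6-yl}methanol | CC1(C)C=Cc2cc(CO)c(O[Si](C(C)C)(C(C)C)C(C)C)cc2O1 | intermediate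
13 | ring A acetophenone with O-prenyl at the future O5 and the ring B benzyl ether at the future O1 | COc1cc(OCC=C(C)C)c(C(C)=O)c(OCc2cc3c(cc2O[Si](C(C)C)(C(C)C)C(C)C)OC(C)(C)C=C3)c1 | intermediate
14 | 2-acetyl-5-methoxy-6-(2-methylbut-3-en-2-yl)-3-({2,2-dimethyl-7-[(triisopropylsilyl)oxy]-2H-chromen-6-yl}methoxy)cyclohexa-2,4-dien-1-one (ortho-dienone, not isolated) | COC1=CC(OCc2cc3c(cc2O[Si](C(C)C)(C(C)C)C(C)C)OC(C)(C)C=C3)=C(C(C)=O)C(=O)C1C(C)(C)C=C | intermediate
15 | 1-[6-hydroxy-4-methoxy-3-(3-methylbut-2-enyl)-2-({2,2-dimethyl-7-[(triisopropylsilyl)oxy]-2H-chromen-6-yl}methoxy)phenyl]ethanone | COc1cc(O)c(C(C)=O)c(OCc2cc3c(cc2O[Si](C(C)C)(C(C)C)C(C)C)OC(C)(C)C=C3)c1CC=C(C)C | intermediate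
16 | O-TIPS ether of 15 | COc1cc(O[Si](C(C)C)(C(C)C)C(C)C)c(C(C)=O)c(OCc2cc3c(cc2O[Si](C(C)C)(C(C)C)C(C)C)OC(C)(C)C=C3)c1CC=C(C)C | intermediate
17 | trifluoroacetyl derivative of 16 (4,4,4-trifluoro-1-arylbutane-1,3-dione) | COc1cc(O[Si](C(C)C)(C(C)C)C(C)C)c(C(=O)CC(=O)C(F)(F)F)c(OCc2cc3c(cc2O[Si](C(C)C)(C(C)C)C(C)C)OC(C)(C)C=C3)c1CC=C(C)C | intermediate
18 | diazomethyl ketone (2-diazo-1-arylethanone) | COc1cc(O[Si](C(C)C)(C(C)C)C(C)C)c(C(=O)C=[N+]=[N-])c(OCc2cc3c(cc2O[Si](C(C)C)(C(C)C)C(C)C)OC(C)(C)C=C3)c1CC=C(C)C | intermediate
19 | (2S)-5,2'-bis-O-TIPS maackiaflavanone A | COc1cc(O[Si](C(C)C)(C(C)C)C(C)C)c2c(c1CC=C(C)C)O[C@H](c1cc3c(cc1O[Si](C(C)C)(C(C)C)C(C)C)OC(C)(C)C=C3)CC2=O | intermediate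
20 | maackiaflavanone A, (2S) | COc1cc(O)c2c(c1CC=C(C)C)O[C@H](c1cc3c(cc1O)OC(C)(C)C=C3)CC2=O | target

**Step count**

Total: 14 steps. Longest linear sequence: 12 steps (from resorcinol 5: steps 3–14).

**Steps most likely to fail**

1. Step 13. The unstabilised carbenoid may discriminate poorly between the two enantiotopic benzylic hydrogens, and part of it may be diverted into ylide formation at O1 with benzyl shift. Fallback: setting out from 18, the diazoketone is decomposed with achiral Rh2(OAc)4 in dilute CH2Cl2 to give racemic 5,2'-bis-O-TIPS maackiaflavanone A F1. Preparative HPLC on a cellulose tris(3,5-dimethylphenylcarbamate) phase then separates the (2S)-enantiomer from the (2R)-enantiomer F2, so that stereocontrol comes from resolution and not from the catalyst. The route is rejoined at 19.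

2. Step 9. The ortho-dienone may enolise before the Cope shift, which would leave a reverse-prenyl group at C6, or the electron-rich benzylic ether may ionise under Lewis acid and heat. Fallback: setting out from 2, the sigmatropic sequence is dropped. Direct C-prenylation of the phenoxide with prenyl bromide 3 in 10% aqueous KOH at 0 °C gives 1-[2,6-dihydroxy-4-methoxy-3-(3-methylbut-2-enyl)phenyl]ethanone F3. TIPSCl and imidazole should silylate the less hindered hydroxyl (the one with a free ortho position) to give 1-[2-hydroxy-4-methoxy-3-(3-methylbut-2-enyl)-6-[(triisopropylsilyl)oxy]phenyl]ethanone F4. Mitsunobu etherification of the remaining hydroxyl, next to the prenyl group, with 12 (PPh3, DIAD) returns to the route at 16.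

3. Step 11. The ortho silyl group may migrate from the phenolic oxygen to the lithium enolate oxygen, or C-acylation may be incomplete at the twisted, doubly ortho-substituted ketone. Fallback: setting out from 16, no metal enolate is made. Condensation with N,N-dimethylformamide dimethyl acetal (neat, about 100 °C) gives the enaminone (E)-3-(dimethylamino)-1-arylprop-2-en-1-one F5. Diazo transfer from p-toluenesulfonyl azide to the enaminone (cycloaddition, then loss of the N-sulfonyl formamidine) returns to the route at 18.

**Further compounds**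

F1 | step 13 | racemic 5,2'-bis-O-TIPS maackiaflavanone A | COc1cc(O[Si](C(C)C)(C(C)C)C(C)C)c2c(c1CC=C(C)C)OC(c1cc3c(cc1O[Si](C(C)C)(C(C)C)C(C)C)OC(C)(C)C=C3)CC2=O
F2 | step 13 | (2R)-5,2'-bis-O-TIPS maackiaflavanone A | COc1cc(O[Si](C(C)C)(C(C)C)C(C)C)c2c(c1CC=C(C)C)O[C@@H](c1cc3c(cc1O[Si](C(C)C)(C(C)C)C(C)C)OC(C)(C)C=C3)CC2=O
F3 | step 9 | 1-[2,6-dihydroxy-4-methoxy-3-(3-methylbut-2-enyl)phenyl]ethanone | COc1cc(O)c(C(C)=O)c(O)c1CC=C(C)C
F4 | step 9 | 1-[2-hydroxy-4-methoxy-3-(3-methylbut-2-enyl)-6-[(triisopropylsilyl)oxy]phenyl]ethanone | COc1cc(O[Si](C(C)C)(C(C)C)C(C)C)c(C(C)=O)c(O)c1CC=C(C)C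
F5 | step 11 | (E)-3-(dimethylamino)-1-[4-methoxy-3-(3-methylbut-2-enyl)-6-[(triisopropylsilyl)oxy]-2-({2,2-dimethyl-7-[(triisopropylsilyl)oxy]-2H-chromen-6-yl}methoxy)phenyl]prop-2-en-1-one | COc1cc(O[Si](C(C)C)(C(C)C)C(C)C)c(C(=O)/C=C/N(C)C)c(OCc2cc3c(cc2O[Si](C(C)C)(C(C)C)C(C)C)OC(C)(C)C=C3)c1CC=C(C)C
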